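**Strategy.** With ring A labelled C1–C6 and ring B C6–C11, the route cuts ring A at C3–C4 and C5–C6. The adjacent quaternary carbons C5 (gem-dimethyl) and C6 (spiro centre shared with ring B), together with the C4 methylene and the oxygen-bearing C3, are read as a 2-spiro-3,3-dimethylcyclobutanone. One keteniminium–alkene [2+2] cycloaddition between a ketal-protected, symmetric ring B carboxamide and 2-methylpropene forms both bonds and the congested C5–C6 junction at once. The four-membered ketone is then enlarged by C1 and C2 to the ring A enone. Ring B is desymmetrised with a chiral base and bromochlorinated, and ring A is finished by C4 bromination and C3 reduction.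

Key step: step 2

Atom labels: ring A = C1 (vinyl methyl)–C2–C3 (O)–C4 (Br)–C5 (CMe2)–C6 (spiro); ring B = C6–C7–C8–C9 (Me, Br)–C10 (Cl)–C11; these coincide with spiro[5.5]undecane numbering and are used for compounds 14–21.

Assumption: acid 1 and (E)-1-bromoprop-1-ene 9 are taken as commercial.

Assumption: the dioxolane survives step 2 because Tf2O is consumed by the far more nucleophilic amide oxygen at low temperature before heating, and collidine keeps the medium buffered.

Assumption: in diketone 14 and alkene 17, ring B reacts through the chair or half-chair with C5 equatorial and C1 axial; the base antipode in step 7 and the facial sense in step 9 follow from this, and the mirror-image base would be used if the sense of step 7 were found reversed.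

Remark: ring B is kept symmetric up to step 6 on purpose, because C6 passes through a planar radical in step 4 and could not hold a configuration earlier.

**Step 1**
Reactants: 1 1,4-dioxaspiro[4.5]decane-8-carboxylic acid; 2 dimethylamine
Product: 4 N,N-dimethyl-1,4-dioxaspiro[4.5]decane-8-carboxamide, via acyl imidazolide 3 (not isolated)
Conditions: CDI, THF, 25 °C; then Me2NH (2 M in THF), 25 °C
Reagents that add atoms: none
Why: Acyl imidazolide formation followed by aminolysis (CDI amide coupling) is neutral enough to leave the acid-labile ketal untouched and creates no stereocentre.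

**Step 2**
Reactants: 4 N,N-dimethyl-1,4-dioxaspiro[4.5]decane-8-carboxamide; 5 2-methylpropene
Product: 8 3,3-dimethyl-8,11-dioxadispiro[3.2.4^7.2^4]tridecan-1-one (spirocyclobutanone with C3 as carbonyl carbon), via keteniminium triflate 6 (not isolated), via cyclobutaniminium triflate 7 (not isolated)
Conditions: Tf2O, 2,4,6-collidine, 2-methylpropene (excess), ClCH2CH2Cl, −20 → 60 °C (sealed tube); then aq. NaHCO3, 25 °C
Reagents that add atoms: water, O
Why: Triflic anhydride O-triflates amide 4 and collidine removes the α-proton, so that triflate leaves with the former amide oxygen and the linear keteniminium ion 6 results; the CH2 terminus of 2-methylpropene bonds to its central carbon (future C3), the tertiary cation at C5 is captured by the enamine carbon C6, and water hydrolyses the resulting iminium salt 7 to ketone 8. The closest known reaction type is the keteniminium–alkene [2+2] cycloaddition of amide-derived keteniminium salts, which gives 2,2-disubstituted cyclobutanones also from 1,1-disubstituted alkenes. The four-membered ring closes in a stepwise polar manner, the second bond forming when the enamine carbon collapses onto the carbocation. No stereocentre arises, because ring B is symmetric and C6 is therefore not yet stereogenic. The step needs regioselectivity (C3–C4 and C5–C6, not the reverse), which is secured because only bonding of the alkene CH2 to the iminium carbon leaves a tertiary cation; it also needs ring closure to outrun proton loss from that cation, which the slim sp-hybridised electrophile and the hindered, weakly basic collidine favour.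

**Step 3**
Reactants: 8 3,3-dimethyl-8,11-dioxadispiro[3.2.4^7.2^4]tridecan-1-one; 9 (E)-1-bromoprop-1-ene
Product: 11 rac-3,3-dimethyl-1-[(E)-prop-1-enyl]-8,11-dioxadispiro[3.2.4^7.2^4]tridecan-1-ol, via (E)-prop-1-enyllithium 10 (not isolated)
Conditions: t-BuLi (2 equiv), Et2O, −78 °C; then 8, −78 → 0 °C; H2O
Reagents that add atoms: none
Why: 1,2-Addition of a vinyllithium, made with retention of the E geometry by bromine–lithium exchange, to the strained and therefore highly electrophilic cyclobutanone gives the tertiary allylic cyclobutanol; the carbinol carbon forms as a racemate, which is immaterial because it becomes a carbonyl carbon again in step 4.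

**Step 4**
Reactants: 11 rac-3,3-dimethyl-1-[(E)-prop-1-enyl]-8,11-dioxadispiro[3.2.4^7.2^4]tridecan-1-ol
Product: 12 rac-9,9,13-trimethyl-1,4-dioxadispiro[4.2.5^8.2^5]pentadecan-11-one (ring A ketone: C3 carbonyl, C1 bearing H and methyl, ring B ketal)
Conditions: [Ir(dF(CF3)ppy)2(5,5′-d(CF3)bpy)]PF6 (2 mol%), 2,4,6-collidine, CH2Cl2, blue LEDs, 25 °C
Reagents that add atoms: none
Why: Photocatalytic proton-coupled electron transfer (excited trivalent iridium oxidant plus collidine) converts the O–H into an alkoxy radical whose strain-driven β-scission cleaves C3–C6 toward the tertiary C6 radical, and this radical recloses by 6-endo Giese-type addition to the methyl-bearing β-carbon C1 of the liberated enone, a known two-carbon ring expansion of 1-alkenylcycloalkanols through alkoxy radicals; C1 forms as a racemate and is flattened in step 5.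

**Step 5**
Reactants: 12 rac-9,9,13-trimethyl-1,4-dioxadispiro[4.2.5^8.2^5]pentadecan-11-one
Product: 13 9,9,13-trimethyl-1,4-dioxadispiro[4.2.5^8.2^5]pentadec-12-en-11-one (ring A enone C1=C2–C3=O, ring B ketal)
Conditions: IBX, 4-methoxypyridine N-oxide, DMSO, 25–40 °C
Reagents that add atoms: none
Why: IBX-mediated α,β-dehydrogenation of a ketone can only run toward C1–C2, because the other α-carbon C4 is flanked by the hydrogen-free C5, so the enone forms regiospecifically, the racemic C1 centre disappears and the molecule becomes achiral, while the ketal tolerates the near-neutral conditions.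

**Step 6**
Reactants: 13 9,9,13-trimethyl-1,4-dioxadispiro[4.2.5^8.2^5]pentadec-12-en-11-one
Product: 14 1,5,5-trimethylspiro[5.5]undec-1-ene-3,9-dione
Conditions: PPTS, acetone/H2O, 55 °C
Reagents that add atoms: water, O
Why: Mild acid-catalysed ketal hydrolysis releases the ring B ketone without disturbing the hindered enone and gives an achiral diketone whose two ring B α-methylenes are enantiotopic.

**Step 7**
Reactants: 14 1,5,5-trimethylspiro[5.5]undec-1-ene-3,9-dione
Product: 16 (6S)-1,5,5-trimethyl-3-oxospiro[5.5]undeca-1,9-dien-9-yl trifluoromethanesulfonate, via lithium enolate 15 (not isolated)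
Conditions: (S,S)-bis(1-phenylethyl)amine·HCl, n-BuLi (2 equiv), THF, −78 °C; then PhNTf2, −78 → 0 °C
Reagents that add atoms: N-phenylbis(trifluoromethanesulfonimide), O=S(=O)(N(c1ccccc1)S(=O)(=O)C(F)(F)F)C(F)(F)F
Why: Enantioselective deprotonation by a chiral lithium amide in the presence of LiCl, known for the desymmetrisation of 4,4-disubstituted cyclohexanones, attacks only the unhindered ring B ketone and, by removing the axial proton at C10 and not the one at C8, makes C6 a stereocentre of defined configuration before the enolate is trapped as its enol triflate.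

**Step 8**
Reactants: 16 (6S)-1,5,5-trimethyl-3-oxospiro[5.5]undeca-1,9-dien-9-yl trifluoromethanesulfonate
Product: 17 (6S)-1,5,5,9-tetramethylspiro[5.5]undeca-1,9-dien-3-one
Conditions: MeZnCl, Pd(PPh3)4 (5 mol%), THF, 50 °C
Reagents that add atoms: methylzinc chloride, C[Zn]Cl
Why: Negishi coupling of the enol triflate under zerovalent palladium catalysis installs the C9 methyl without moving the double bond, tolerates the enone and touches no stereocentre.

**Step 9**
Reactants: 17 (6S)-1,5,5,9-tetramethylspiro[5.5]undeca-1,9-dien-3-one
Product: 18 (6S,9S,10S)-9-bromo-10-chloro-1,5,5,9-tetramethylspiro[5.5]undec-1-en-3-one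
Conditions: NBS, n-Bu4NCl (3 equiv), CH2Cl2, −40 → 0 °C
Reagents that add atoms: N-bromosuccinimide, O=C1CCC(=O)N1Br; tetrabutylammonium chloride, CCCC[N+](CCCC)(CCCC)CCCC.[Cl-]
Why: In this anti bromochlorination, Br+ should add to the ring B alkene face away from the axial C1 arm, whose vinyl methyl hangs over that ring, and chloride should open the bromonium ion trans-diaxially at the secondary carbon C10, as in the bromochlorination of conformationally biased trisubstituted cyclohexenes such as 5-ene steroids; this places Br on C9 cis to C5 and Cl on C10 cis to C1, while the electron-poor enone alkene of ring A stays inert.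

**Step 10**
Reactants: 18 (6S,9S,10S)-9-bromo-10-chloro-1,5,5,9-tetramethylspiro[5.5]undec-1-en-3-one
Product: 20 (4R,6R,9S,10S)-4,9-dibromo-10-chloro-1,5,5,9-tetramethylspiro[5.5]undec-1-en-3-one, via silyl dienol ether 19 (not isolated)
Conditions: LiN(SiMe3)2, Me3SiCl, THF, −78 °C; then NBS, THF, −78 → −40 °C
Reagents that add atoms: N-bromosuccinimide, O=C1CCC(=O)N1Br
Why: Kinetic α′-deprotonation of the enone with in situ silylation gives the cross-conjugated 2-silyloxydiene, which NBS brominates at C4 only; bromine is expected to enter anti to the pseudo-axial C5 methyl of the ring A twist conformer selected by the ring B substituents, that is on the ring A face that carries C11, a sense that rests on conformational analysis and has to be confirmed.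

**Step 11**
Reactants: 20 (4R,6R,9S,10S)-4,9-dibromo-10-chloro-1,5,5,9-tetramethylspiro[5.5]undec-1-en-3-one
Product: 21 (3S,4R,6R,9S,10S)-4,9-dibromo-10-chloro-1,5,5,9-tetramethylspiro[5.5]undec-1-en-3-ol (target)
Conditions: i-Bu2AlH, CH2Cl2, −78 °C; aq. potassium sodium tartrate
Reagents that add atoms: none
Why: 1,2-Reduction of the α-bromo enone by i-Bu2AlH delivers hydride to the carbonyl face anti to the adjacent C–Br bond, which should give the cis-bromohydrin with (3S) configuration without reducing any carbon–halogen bond.

**Compound list**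

1 | 1,4-dioxaspiro[4.5]decane-8-carboxylic acid | OC(=O)C1CCC2(CC1)OCCO2 | starting material
2 | dimethylamine | CNC | starting material
3 | 1-(1,4-dioxaspiro[4.5]decane-8-carbonyl)imidazole (acyl imidazolide) | O=C(C1CCC2(CC1)OCCO2)n1ccnc1 | intermediate (not isolated)
4 | N,N-dimethyl-1,4-dioxaspiro[4.5]decane-8-carboxamide | CN(C)C(=O)C1CCC2(CC1)OCCO2 | intermediate
5 | 2-methylpropene | C=C(C)C | starting material
6 | N-(1,4-dioxaspiro[4.5]decan-8-ylidenemethylidene)-N-methylmethanaminium triflate (keteniminium triflate) | C[N+](C)=C=C1CCC2(CC1)OCCO2.[O-]S(=O)(=O)C(F)(F)F | intermediate (not isolated)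
7 | N-(3,3-dimethyl-8,11-dioxadispiro[3.2.4^7.2^4]tridecan-1-ylidene)-N-methylmethanaminium triflate (cyclobutaniminium triflate) | C[N+](C)=C1CC(C)(C)C12CCC3(CC2)OCCO3.[O-]S(=O)(=O)C(F)(F)F | intermediate (not isolated)
8 | 3,3-dimethyl-8,11-dioxadispiro[3.2.4^7.2^4]tridecan-1-one | O=C1CC(C)(C)C12CCC3(CC2)OCCO3 | intermediate
9 | (E)-1-bromoprop-1-ene | C/C=C/Br | starting material
10 | (E)-prop-1-enyllithium | [Li]/C=C/C | intermediate (not isolated)
11 | rac-3,3-dimethyl-1-[(E)-prop-1-enyl]-8,11-dioxadispiro[3.2.4^7.2^4]tridecan-1-ol | C/C=C/C1(O)CC(C)(C)C12CCC3(CC2)OCCO3 | intermediate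
12 | rac-9,9,13-trimethyl-1,4-dioxadispiro[4.2.5^8.2^5]pentadecan-11-one | CC1CC(=O)CC(C)(C)C12CCC3(CC2)OCCO3 | intermediate
13 | 9,9,13-trimethyl-1,4-dioxadispiro[4.2.5^8.2^5]pentadec-12-en-11-one | CC1=CC(=O)CC(C)(C)C12CCC3(CC2)OCCO3 | intermediate
14 | 1,5,5-trimethylspiro[5.5]undec-1-ene-3,9-dione | CC1=CC(=O)CC(C)(C)C12CCC(=O)CC2 | intermediate
15 | lithium (6S)-1,5,5-trimethyl-3-oxospiro[5.5]undeca-1,9-dien-9-olate | CC1=CC(=O)CC(C)(C)[C@@]12CCC(O[Li])=CC2 | intermediate (not isolated)
16 | (6S)-1,5,5-trimethyl-3-oxospiro[5.5]undeca-1,9-dien-9-yl trifluoromethanesulfonate | CC1=CC(=O)CC(C)(C)[C@@]12CCC(OS(=O)(=O)C(F)(F)F)=CC2 | intermediate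
17 | (6S)-1,5,5,9-tetramethylspiro[5.5]undeca-1,9-dien-3-one | CC1=CC(=O)CC(C)(C)[C@@]12CCC(C)=CC2 | intermediate
18 | (6S,9S,10S)-9-bromo-10-chloro-1,5,5,9-tetramethylspiro[5.5]undec-1-en-3-one | CC1=CC(=O)CC(C)(C)[C@@]12CC[C@](C)(Br)[C@@H](Cl)C2 | intermediate
19 | [(6R,9S,10S)-9-bromo-10-chloro-1,5,5,9-tetramethylspiro[5.5]undeca-1,3-dien-3-yl]oxy-trimethylsilane | CC1=CC(O[Si](C)(C)C)=CC(C)(C)[C@@]12CC[C@](C)(Br)[C@@H](Cl)C2 | intermediate (not isolated)
20 | (4R,6R,9S,10S)-4,9-dibromo-10-chloro-1,5,5,9-tetramethylspiro[5.5]undec-1-en-3-one | CC1=CC(=O)[C@H](Br)C(C)(C)[C@@]12CC[C@](C)(Br)[C@@H](Cl)C2 | intermediate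
21 | (3S,4R,6R,9S,10S)-4,9-dibromo-10-chloro-1,5,5,9-tetramethylspiro[5.5]undec-1-en-3-ol | CC1=C[C@H](O)[C@H](Br)C(C)(C)[C@@]12CC[C@](C)(Br)[C@@H](Cl)C2 | target

Total step count: 11. Longest linear sequence: 11 steps (1 → 21).

**Steps most likely to fail**

Step 9. The bromonium ion may be opened at the tertiary carbon (Markovnikov sense, chlorine ending on C9 and bromine on C10), or bromine may be delivered to the other alkene face, so that regiochemistry or the relation of C9/C10 to C6 is lost. The fallback sets out from 17 and fixes the constitution by oxygen chemistry. Epoxidation with mCPBA (NaHCO3, CH2Cl2, 0 °C) should take place on the same open face and give the epoxide F1, with the oxirane oxygen cis to C5. LiCl/AcOH in THF, which opens oxiranes at the less substituted carbon, should attack C10 trans-diaxially and give the chlorohydrin F2. Me3SiBr in CH2Cl2 at −20 °C then replaces the tertiary hydroxyl by bromide with retention, through the chloronium ion formed by the anti-periplanar C10 chlorine, and the route is rejoined at 18.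

Step 4. Recombination of the hindered tertiary C6 radical with the methyl-bearing enone terminus may be too slow, so that the ring-opened radical is reduced or adds intermolecularly before ring A closes. The fallback sets out from 11 and uses two-electron chemistry: KH and 18-crown-6 in THF (0 → 25 °C) give the potassium alkoxide F3, whose alkoxide-accelerated 1,3-shift (cleavage of C3–C6 and rebonding of C6 to C1) leads to the potassium enolate F4; protonation with aq. NH4Cl rejoins the route at 12.

Step 2. Because two fully substituted carbons must bond, the tertiary cation may lose a proton before the ring closes (ene-type acylation of the alkene), and triflic anhydride or triflic acid may open the ketal. The fallback sets out from 4 and generates the keteniminium ion without any triflic species. Oxalyl chloride in CH2Cl2 gives the chloroiminium chloride F5, and Et3N converts it into the distillable α-chloroenamine F6. AgBF4 in CH2Cl2 with excess 2-methylpropene (−40 → 25 °C) abstracts chloride to give the keteniminium tetrafluoroborate F7, which cycloadds to the cyclobutaniminium tetrafluoroborate F8; aqueous NaHCO3 hydrolysis rejoins the route at 8.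

**Further compounds**

F1 | step 9 | (6S,9S,10R)-9,10-epoxy-1,5,5,9-tetramethylspiro[5.5]undec-1-en-3-one (oxirane oxygen cis to C5) | CC1=CC(=O)CC(C)(C)[C@@]12CC[C@]3(C)O[C@@H]3C2
F2 | step 9 | (6S,9S,10S)-10-chloro-9-hydroxy-1,5,5,9-tetramethylspiro[5.5]undec-1-en-3-one | CC1=CC(=O)CC(C)(C)[C@@]12CC[C@](C)(O)[C@@H](Cl)C2
F3 | step 4 | potassium rac-3,3-dimethyl-1-[(E)-prop-1-enyl]-8,11-dioxadispiro[3.2.4^7.2^4]tridecan-1-olate | C/C=C/C1(O[K])CC(C)(C)C12CCC3(CC2)OCCO3
F4 | step 4 | potassium rac-9,9,13-trimethyl-1,4-dioxadispiro[4.2.5^8.2^5]pentadec-11-en-11-olate | CC1C=C(O[K])CC(C)(C)C12CCC3(CC2)OCCO3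
F5 | step 2 | N-[chloro(1,4-dioxaspiro[4.5]decan-8-yl)methylidene]-N-methylmethanaminium chloride | C[N+](C)=C(Cl)C1CCC2(CC1)OCCO2.[Cl-]
F6 | step 2 | 1-chloro-1-(1,4-dioxaspiro[4.5]decan-8-ylidene)-N,N-dimethylmethanamine | CN(C)C(Cl)=C1CCC2(CC1)OCCO2
F7 | step 2 | N-(1,4-dioxaspiro[4.5]decan-8-ylidenemethylidene)-N-methylmethanaminium tetrafluoroborate | C[N+](C)=C=C1CCC2(CC1)OCCO2.F[B-](F)(F)F
F8 | step 2 | N-(3,3-dimethyl-8,11-dioxadispiro[3.2.4^7.2^4]tridecan-1-ylidene)-N-methylmethanaminium tetrafluoroborate | C[N+](C)=C1CC(C)(C)C12CCC3(CC2)OCCO3.F[B-](F)(F)F
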